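**Plan**
- Retrosynthesis: (a) the C3–H and C3''–H bonds are cut last, back to a bis(silyl enol ether) of the protected biflavanone. (b) The C2–C3 bond of ring C in the methoxy half is cut back to a p-methoxybenzyl aryl ether carrying a C3=C4 enol acetate. (c) The C3–C3'' link is cut, as an exocyclic C=C, back to a flavanone and an arylglyoxal. (d) The C2''–aryl bond is cut back to a chromone and an arylboronic acid.
- Enabling feature: C2 carries ring oxygen O1 and the 4-methoxyphenyl ring B, so it is the benzylic carbon of a p-methoxybenzyl ether of the ring A phenol, and C3 is alpha to the C4 ketone. Hydride loss at C2 and attack by the C3 enol carbon turns a "protecting group" into C2 plus ring B and closes ring C.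
- Forward order: ring C'' (chromone, then flavanone of the hydroxy half), the C3''–C3 link by condensation, ring C by the oxidative closure, re-setting of C3/C3'', debenzylation.
- Stereochemistry: C2'' comes from catalysis (asymmetric conjugate arylation). C3'' is made cis by hydrogenation so that it can relay. C2 is relayed from C3'' in the ring closure, with a temporary trans C3. The final C3 and C3'' configurations come from kinetic protonation anti to each C2 aryl group.

Key step: step 8

Assumption: compound 1 is taken as purchasable (otherwise one selective dibenzylation of 2',4',6'-trihydroxyacetophenone with benzyl bromide and K2CO3).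
Assumption: (R)-t-BuPyOx is taken to deliver the 2S flavanone in step 2; if the sense proves opposite, the (S)-ligand is used.

Step 1
Reactants: 1 1-[2,4-bis(benzyloxy)-6-hydroxyphenyl]ethan-1-one
Product: 3 5,7-bis(benzyloxy)-4H-chromen-4-one, via enaminone 2 (not isolated)
Conditions: Me2NCH(OMe)2, toluene, 100 °C; then AcOH, 80 °C
Reagents that add atoms: N,N-dimethylformamide dimethyl acetal, COC(OC)N(C)C
Why: Enaminone formation from the methyl ketone followed by acid-promoted addition–elimination of the ortho phenol (enaminone chromone synthesis) is the standard entry to 3-unsubstituted chromones; no stereocenter is formed.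

Step 2
Reactants: 3 5,7-bis(benzyloxy)-4H-chromen-4-one; 4 4-(benzyloxy)phenylboronic acid
Product: 5 (2S)-5,7-bis(benzyloxy)-2-[4-(benzyloxy)phenyl]-2,3-dihydro-4H-chromen-4-one
Conditions: Pd(OCOCF3)2 (5 mol %), (R)-t-BuPyOx (6 mol %), NH4PF6 (30 mol %), H2O (5 equiv), ClCH2CH2Cl, 60 °C
Reagents that add atoms: none
Why: Palladium-catalysed asymmetric conjugate addition of an arylboronic acid to a chromone is a known route to 2-arylchroman-4-ones; the pyridine-oxazoline ligand differentiates the enone faces in the aryl-palladium insertion and so should set C2'' as S, after which the palladium enolate is protonated by water.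

Step 3
Reactants: 1 1-[2,4-bis(benzyloxy)-6-hydroxyphenyl]ethan-1-one; 6 4-methoxybenzyl chloride
Product: 7 1-[2,4-bis(benzyloxy)-6-[(4-methoxyphenyl)methoxy]phenyl]ethan-1-one
Conditions: K2CO3, Bu4NI (cat.), DMF, 60 °C
Reagents that add atoms: none
Why: Williamson etherification of the hydrogen-bonded ortho phenol with a benzylic chloride under iodide catalysis; this 4-methoxybenzyl group is the future C2 and ring B of the methoxy half.

Step 4
Reactants: 7 1-[2,4-bis(benzyloxy)-6-[(4-methoxyphenyl)methoxy]phenyl]ethan-1-one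
Product: 8 2-[2,4-bis(benzyloxy)-6-[(4-methoxyphenyl)methoxy]phenyl]-2-oxoacetaldehyde
Conditions: SeO2 (1.5 equiv), 1,4-dioxane/H2O (20:1), 90 °C
Reagents that add atoms: selenium dioxide, O=[Se]=O
Why: Riley oxidation of an aryl methyl ketone to the arylglyoxal, for which electron-rich alkoxyacetophenones are typical substrates.

Step 5
Reactants: 5 (2S)-5,7-bis(benzyloxy)-2-[4-(benzyloxy)phenyl]-2,3-dihydro-4H-chromen-4-one; 8 2-[2,4-bis(benzyloxy)-6-[(4-methoxyphenyl)methoxy]phenyl]-2-oxoacetaldehyde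
Product: 9 (2R,3E)-5,7-bis(benzyloxy)-2-[4-(benzyloxy)phenyl]-3-{2-[2,4-bis(benzyloxy)-6-[(4-methoxyphenyl)methoxy]phenyl]-2-oxoethylidene}-2,3-dihydro-4H-chromen-4-one (same spatial arrangement at C2 as in 5; the descriptor changes because C3 is now sp2)
Conditions: piperidine (0.2 equiv), AcOH (0.2 equiv), toluene, 4 Å molecular sieves, 40 °C
Reagents that add atoms: none
Why: Amine/acid-catalysed aldol (Knoevenagel-type) condensation of a flavanone at C3 with an aldehyde to the (E)-3-ylidene flavanone is known for aryl aldehydes; only the unhindered aldehyde carbon of 8 should react, and the buffered medium is chosen to keep C2'' from ring-opening epimerization.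

Step 6
Reactants: 9 the (2R,3E)-ylidene flavanone
Product: 10 (2S,3S)-5,7-bis(benzyloxy)-2-[4-(benzyloxy)phenyl]-3-{2-[2,4-bis(benzyloxy)-6-[(4-methoxyphenyl)methoxy]phenyl]-2-oxoethyl}-2,3-dihydro-4H-chromen-4-one (2,3-cis)
Conditions: H2 (1 atm), 10% Pd/C, Ph2S (0.01 equiv), EtOAc, 23 °C
Reagents that add atoms: none
Why: Hydrogenation over diphenyl sulfide-poisoned palladium on carbon reduces conjugated C=C bonds without cleaving benzyl ethers or aryl ketones; syn delivery of H2 to the exocyclic alkene from the face opposite the pseudoaxial C2'' aryl group should put C3''–H trans to the aryl group and the side chain cis (3''S), the configuration needed for the relay in step 8.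

Step 7
Reactants: 10 the (2S,3S)-cis diketone
Product: 12 (1Z)-1-[2,4-bis(benzyloxy)-6-[(4-methoxyphenyl)methoxy]phenyl]-2-{(2S,3S)-5,7-bis(benzyloxy)-2-[4-(benzyloxy)phenyl]-4-oxo-3,4-dihydro-2H-chromen-3-yl}ethenyl acetate, via lithium (Z)-enolate 11 (not isolated)
Conditions: LiN(SiMe3)2 (1.05 equiv), THF, −78 °C; then Ac2O, −78 to 0 °C
Reagents that add atoms: acetic anhydride, CC(=O)OC(C)=O
Why: Kinetic deprotonation with the hindered lithium amide should remove a proton of the side-chain CH2 (C3) rather than the shielded ring methine C3''–H, aryl ketones give the (Z)-O-enolate, and O-acetylation traps it as the enol acetate (enolate O-acylation).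

Step 8
Reactants: 12 the (Z)-enol acetate
Product: 14 (2S,3R)-5,7-bis(benzyloxy)-3-{(2S,3S)-5,7-bis(benzyloxy)-2-[4-(benzyloxy)phenyl]-4-oxo-3,4-dihydro-2H-chromen-3-yl}-2-(4-methoxyphenyl)-2,3-dihydro-4H-chromen-4-one, via oxocarbenium ion pair 13 (not isolated)
Conditions: DDQ (1.3 equiv), 2,6-dichloropyridine (3 equiv), LiClO4 (0.2 equiv), 4 Å molecular sieves, ClCH2CH2Cl, 23 °C; aqueous NaHCO3 work-up
Reagents that add atoms: none
Why: Proposed new method: DDQ should abstract hydride from the p-methoxybenzyl methylene (future C2), the C–H best stabilised by the anisyl ring and O1, to give the (E)-aryloxycarbenium ion pair 13, whose cationic carbon is attacked by C3 of the tethered (Z)-enol acetate while the acetyl group passes to the DDQH anion or 2,6-dichloropyridine; the closest known reaction type is the DDQ-mediated oxidative cyclization of p-methoxybenzyl alkyl ethers onto enol acetates (an oxidatively triggered Mukaiyama-type addition giving tetrahydropyran-4-ones), not yet shown for phenol-derived ethers or for chromanone formation. Ring C closes in the 6-(enolendo)-endo-trig mode through a half-chair in which O1, C8a, C4a and C4 stay in the arene plane. C2 and C3 are formed together, and the (E)-oxocarbenium and (Z)-enol geometries place the anisyl group and the C3 substituent both pseudoequatorial, i.e. 2,3-trans. Their absolute sense is relayed from C3'': with C3''–H eclipsing the enol double bond (A(1,3) strain with the cis acetoxy group), the C2'' branch with its gauche aryl group shields one enol face, so C2 should add from the C4'' side and give 3R and therefore 2S. The step needs chemoselective hydride removal at the one p-methoxybenzyl CH2 among five benzyl ether CH2 groups and the C2''–H of the existing chromanone, secured by the p-methoxy donor and by the deactivating beta-carbonyl at C2''–H, and regioselective C–C bond formation, secured because only C3 can reach C2 through a six-membered transition state. The C3 configuration formed here serves only as the relay to C2 and is corrected in step 10.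

Step 9
Reactants: 14 the (2S,3R)/(2''S,3''S) biflavanone
Product: 15 (2R,2'R)-5,5',7,7'-tetrakis(benzyloxy)-2'-[4-(benzyloxy)phenyl]-2-(4-methoxyphenyl)-4,4'-bis[(trimethylsilyl)oxy]-2H,2'H-3,3'-bichromene (same spatial arrangement at both C2 centres as in 14; the descriptors change by the sequence rule only)
Conditions: Me3SiOSO2CF3 (5 equiv), Et3N (8 equiv), CH2Cl2, 0 to 23 °C
Reagents that add atoms: trimethylsilyl trifluoromethanesulfonate, C[Si](C)(C)OS(=O)(=O)C(F)(F)F
Why: Soft enolization of both ketones with silyl triflate and amine (silyl enol ether formation) erases C3 and C3'' while the ether-bearing C2 and C2'' are untouched.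

Step 10
Reactants: 15 the bis(trimethylsilyl enol ether)
Product: 16 (2S,3S)-5,7-bis(benzyloxy)-3-{(2S,3S)-5,7-bis(benzyloxy)-2-[4-(benzyloxy)phenyl]-4-oxo-3,4-dihydro-2H-chromen-3-yl}-2-(4-methoxyphenyl)-2,3-dihydro-4H-chromen-4-one (both halves 2,3-cis)
Conditions: AcOH (10 equiv), Bu4NF (2.5 equiv), THF, −78 °C
Reagents that add atoms: none
Why: Fluoride cleavage of each silyl enol ether in the presence of acetic acid should give irreversible kinetic C-protonation (protodesilylation); in each 2H-chromene the C2 aryl group is pseudoaxial (A(1,2) strain with the C3 substituent) and the proton enters from the opposite face, which places H3 trans to the aryl group and so gives 3S and 3''S.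

Step 11
Reactants: 16 the cis,cis penta-O-benzyl biflavanone
Product: 17 sikokianin A, (2S,3S)-3-[(2S,3S)-5,7-dihydroxy-2-(4-hydroxyphenyl)-4-oxo-3,4-dihydro-2H-chromen-3-yl]-5,7-dihydroxy-2-(4-methoxyphenyl)-2,3-dihydro-4H-chromen-4-one
Conditions: H2 (1 atm), 10% Pd/C, EtOAc/MeOH (1:1), 23 °C
Reagents that add atoms: none
Why: Neutral hydrogenolysis of the five benzyl ethers over palladium on carbon (O-debenzylation) should leave the methyl ether and the epimerizable cis alpha-stereocenters untouched.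

**Compound list**
1 | 1-[2,4-bis(benzyloxy)-6-hydroxyphenyl]ethan-1-one | CC(=O)c1c(O)cc(OCc2ccccc2)cc1OCc1ccccc1 | starting material
2 | (2E)-1-[2,4-bis(benzyloxy)-6-hydroxyphenyl]-3-(dimethylamino)prop-2-en-1-one | CN(C)/C=C/C(=O)c1c(O)cc(OCc2ccccc2)cc1OCc1ccccc1 | intermediate (not isolated)
3 | 5,7-bis(benzyloxy)-4H-chromen-4-one | O=c1ccoc2cc(OCc3ccccc3)cc(OCc3ccccc3)c12 | intermediate
4 | 4-(benzyloxy)phenylboronic acid | OB(O)c1ccc(OCc2ccccc2)cc1 | starting material
5 | (2S)-5,7-bis(benzyloxy)-2-[4-(benzyloxy)phenyl]-2,3-dihydro-4H-chromen-4-one | O=C1C[C@@H](c2ccc(OCc3ccccc3)cc2)Oc2cc(OCc3ccccc3)cc(OCc3ccccc3)c12 | intermediate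
6 | 4-methoxybenzyl chloride | COc1ccc(CCl)cc1 | starting material
7 | 1-[2,4-bis(benzyloxy)-6-[(4-methoxyphenyl)methoxy]phenyl]ethan-1-one | CC(=O)c1c(OCc2ccc(OC)cc2)cc(OCc2ccccc2)cc1OCc1ccccc1 | intermediate
8 | 2-[2,4-bis(benzyloxy)-6-[(4-methoxyphenyl)methoxy]phenyl]-2-oxoacetaldehyde | O=CC(=O)c1c(OCc2ccc(OC)cc2)cc(OCc2ccccc2)cc1OCc1ccccc1 | intermediate
9 | (2R,3E)-5,7-bis(benzyloxy)-2-[4-(benzyloxy)phenyl]-3-{2-[2,4-bis(benzyloxy)-6-[(4-methoxyphenyl)methoxy]phenyl]-2-oxoethylidene}-2,3-dihydro-4H-chromen-4-one | O=C1/C(=C/C(=O)c2c(OCc3ccc(OC)cc3)cc(OCc3ccccc3)cc2OCc2ccccc2)[C@@H](c2ccc(OCc3ccccc3)cc2)Oc2cc(OCc3ccccc3)cc(OCc3ccccc3)c12 | intermediate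
10 | (2S,3S)-5,7-bis(benzyloxy)-2-[4-(benzyloxy)phenyl]-3-{2-[2,4-bis(benzyloxy)-6-[(4-methoxyphenyl)methoxy]phenyl]-2-oxoethyl}-2,3-dihydro-4H-chromen-4-one | O=C(C[C@@H]1C(=O)c2c(OCc3ccccc3)cc(OCc3ccccc3)cc2O[C@@H]1c1ccc(OCc2ccccc2)cc1)c1c(OCc2ccc(OC)cc2)cc(OCc2ccccc2)cc1OCc1ccccc1 | intermediate
11 | lithium (Z)-enolate of 10 at the side-chain ketone | [Li+].[O-]/C(=C\[C@@H]1C(=O)c2c(OCc3ccccc3)cc(OCc3ccccc3)cc2O[C@@H]1c1ccc(OCc2ccccc2)cc1)c1c(OCc2ccc(OC)cc2)cc(OCc2ccccc2)cc1OCc1ccccc1 | intermediate (not isolated)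
12 | (1Z)-1-[2,4-bis(benzyloxy)-6-[(4-methoxyphenyl)methoxy]phenyl]-2-{(2S,3S)-5,7-bis(benzyloxy)-2-[4-(benzyloxy)phenyl]-4-oxo-3,4-dihydro-2H-chromen-3-yl}ethenyl acetate | CC(=O)O/C(=C\[C@@H]1C(=O)c2c(OCc3ccccc3)cc(OCc3ccccc3)cc2O[C@@H]1c1ccc(OCc2ccccc2)cc1)c1c(OCc2ccc(OC)cc2)cc(OCc2ccccc2)cc1OCc1ccccc1 | intermediate
13 | (E)-aryloxy(4-methoxyphenyl)methylium (oxocarbenium) ion derived from 12, paired with the 2,3-dichloro-5,6-dicyano-4-hydroxyphenolate anion | CC(=O)O/C(=C\[C@@H]1C(=O)c2c(OCc3ccccc3)cc(OCc3ccccc3)cc2O[C@@H]1c1ccc(OCc2ccccc2)cc1)c1c(/[O+]=C/c2ccc(OC)cc2)cc(OCc2ccccc2)cc1OCc1ccccc1.[O-]c1c(Cl)c(Cl)c(O)c(C#N)c1C#N | intermediate (not isolated)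
14 | (2S,3R)-5,7-bis(benzyloxy)-3-{(2S,3S)-5,7-bis(benzyloxy)-2-[4-(benzyloxy)phenyl]-4-oxo-3,4-dihydro-2H-chromen-3-yl}-2-(4-methoxyphenyl)-2,3-dihydro-4H-chromen-4-one | COc1ccc([C@H]2Oc3cc(OCc4ccccc4)cc(OCc4ccccc4)c3C(=O)[C@@H]2[C@@H]2C(=O)c3c(OCc4ccccc4)cc(OCc4ccccc4)cc3O[C@@H]2c2ccc(OCc3ccccc3)cc2)cc1 | intermediate
15 | (2R,2'R)-5,5',7,7'-tetrakis(benzyloxy)-2'-[4-(benzyloxy)phenyl]-2-(4-methoxyphenyl)-4,4'-bis[(trimethylsilyl)oxy]-2H,2'H-3,3'-bichromene | COc1ccc([C@H]2Oc3cc(OCc4ccccc4)cc(OCc4ccccc4)c3C(O[Si](C)(C)C)=C2C2=C(O[Si](C)(C)C)c3c(OCc4ccccc4)cc(OCc4ccccc4)cc3O[C@@H]2c2ccc(OCc3ccccc3)cc2)cc1 | intermediate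
16 | (2S,3S)-5,7-bis(benzyloxy)-3-{(2S,3S)-5,7-bis(benzyloxy)-2-[4-(benzyloxy)phenyl]-4-oxo-3,4-dihydro-2H-chromen-3-yl}-2-(4-methoxyphenyl)-2,3-dihydro-4H-chromen-4-one | COc1ccc([C@H]2Oc3cc(OCc4ccccc4)cc(OCc4ccccc4)c3C(=O)[C@H]2[C@@H]2C(=O)c3c(OCc4ccccc4)cc(OCc4ccccc4)cc3O[C@@H]2c2ccc(OCc3ccccc3)cc2)cc1 | intermediate
17 | sikokianin A | COc1ccc([C@H]2Oc3cc(O)cc(O)c3C(=O)[C@H]2[C@@H]2C(=O)c3c(O)cc(O)cc3O[C@@H]2c2ccc(O)cc2)cc1 | target

**Step count and risks**
Total step count: 11. Longest linear sequence: 9 steps (steps 1, 2, 5, 6, 7, 8, 9, 10, 11; the branch through steps 3 and 4 is equally long).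

Steps most likely to fail:

1. Step 8 (proposed new method). The hydride abstraction may be too slow at an aryl p-methoxybenzyl ether whose oxygen is conjugated to the acyl arene. The oxidant may instead attack C2''–H of the existing chromanone (over-oxidation towards a flavone). The facial selectivity at C3 or the trans closure may be poor, so that C2 forms as a mixture. The fallback sets C2 by catalysis instead of relay: it sets out from 3 (and uses 5) and comes back at 15. Chromone 3 is arylated with 4-methoxyphenylboronic acid under the conditions of step 2 to give (2S)-5,7-bis(benzyloxy)-2-(4-methoxyphenyl)-2,3-dihydro-4H-chromen-4-one F1. F1 is O-silylated with i-Pr2Si(OSO2CF3)2/Et3N (CH2Cl2, −78 °C) and 5 is then added with more Et3N to give the unsymmetrical diisopropylsilylene bis(enol ether) F2. Oxidation with (NH4)2Ce(NO3)6/NaHCO3 (MeCN, −10 °C; silicon-tethered oxidative enolate heterocoupling) forms the C3–C3'' bond and gives the 3,3''-linked diketone F3 as a mixture at C3 and C3'' with both C2 centres S. Me3SiOSO2CF3/Et3N as in step 9 converts every C3/C3'' isomer of F3 into 15.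

2. Step 5. The amine catalyst may cause reversible ring opening of the flavanone (erosion of C2''), or the exocyclic double bond may migrate into the ring (aromatisation to a chromone with loss of C2''). The fallback avoids any free enolate: it sets out from 5 and comes back at 9. Compound 5 is converted with Me3SiOSO2CF3/Et3N (CH2Cl2, 0 °C) into the silyl enol ether (2S)-5,7-bis(benzyloxy)-2-[4-(benzyloxy)phenyl]-4-[(trimethylsilyl)oxy]-2H-chromene F4. A BF3·OEt2-mediated Mukaiyama aldol addition to the aldehyde carbon of 8 (CH2Cl2, −78 °C) gives the beta-hydroxy diketone F5. MeSO2Cl/Et3N (CH2Cl2, 0 °C) gives the mesylate F6, which eliminates in the flask to 9.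

3. Step 7. Deprotonation may occur in part at the ring methine C3''–H, with loss of the cis configuration needed for the relay or with ring opening by beta-elimination of the aryloxide. The fallback replaces the lithium amide by soft enolization: it sets out from 10 and comes back at 12. Compound 10 is treated with Me3SiOSO2CF3 (1.0 equiv)/Et3N (CH2Cl2, −78 °C) to silylate the ketone with the unhindered alpha-CH2 and give the mono(trimethylsilyl enol ether) F7. Fluoride-catalysed O-acylation with acetyl fluoride (CH3COF, Bu4N Ph3SiF2 cat., THF, −78 °C) converts F7 regiospecifically into 12.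

Further compounds
F1 | step 8 | (2S)-5,7-bis(benzyloxy)-2-(4-methoxyphenyl)-2,3-dihydro-4H-chromen-4-one | COc1ccc([C@@H]2CC(=O)c3c(OCc4ccccc4)cc(OCc4ccccc4)cc3O2)cc1
F2 | step 8 | {[(2S)-5,7-bis(benzyloxy)-2-(4-methoxyphenyl)-2H-chromen-4-yl]oxy}{[(2S)-5,7-bis(benzyloxy)-2-[4-(benzyloxy)phenyl]-2H-chromen-4-yl]oxy}di(propan-2-yl)silane | COc1ccc([C@@H]2C=C(O[Si](C(C)C)(C(C)C)OC3=C[C@@H](c4ccc(OCc5ccccc5)cc4)Oc4cc(OCc5ccccc5)cc(OCc5ccccc5)c43)c3c(OCc4ccccc4)cc(OCc4ccccc4)cc3O2)cc1
F3 | step 8 | (2S)-5,7-bis(benzyloxy)-3-{(2S)-5,7-bis(benzyloxy)-2-[4-(benzyloxy)phenyl]-4-oxo-3,4-dihydro-2H-chromen-3-yl}-2-(4-methoxyphenyl)-2,3-dihydro-4H-chromen-4-one, mixture at C3 and C3'' | COc1ccc([C@H]2Oc3cc(OCc4ccccc4)cc(OCc4ccccc4)c3C(=O)C2C2C(=O)c3c(OCc4ccccc4)cc(OCc4ccccc4)cc3O[C@@H]2c2ccc(OCc3ccccc3)cc2)cc1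
F4 | step 5 | (2S)-5,7-bis(benzyloxy)-2-[4-(benzyloxy)phenyl]-4-[(trimethylsilyl)oxy]-2H-chromene | C[Si](C)(C)OC1=C[C@@H](c2ccc(OCc3ccccc3)cc2)Oc2cc(OCc3ccccc3)cc(OCc3ccccc3)c21
F5 | step 5 | (2S)-5,7-bis(benzyloxy)-2-[4-(benzyloxy)phenyl]-3-{2-[2,4-bis(benzyloxy)-6-[(4-methoxyphenyl)methoxy]phenyl]-1-hydroxy-2-oxoethyl}-2,3-dihydro-4H-chromen-4-one, mixture at C3 and the carbinol carbon | O=C1C(C(O)C(=O)c2c(OCc3ccc(OC)cc3)cc(OCc3ccccc3)cc2OCc2ccccc2)[C@@H](c2ccc(OCc3ccccc3)cc2)Oc2cc(OCc3ccccc3)cc(OCc3ccccc3)c12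
F6 | step 5 | methanesulfonate ester of F5 at the carbinol oxygen | O=C1C(C(OS(C)(=O)=O)C(=O)c2c(OCc3ccc(OC)cc3)cc(OCc3ccccc3)cc2OCc2ccccc2)[C@@H](c2ccc(OCc3ccccc3)cc2)Oc2cc(OCc3ccccc3)cc(OCc3ccccc3)c12
F7 | step 7 | (2S,3S)-5,7-bis(benzyloxy)-2-[4-(benzyloxy)phenyl]-3-{(2Z)-2-[2,4-bis(benzyloxy)-6-[(4-methoxyphenyl)methoxy]phenyl]-2-[(trimethylsilyl)oxy]ethenyl}-2,3-dihydro-4H-chromen-4-one | C[Si](C)(C)O/C(=C\[C@@H]1C(=O)c2c(OCc3ccccc3)cc(OCc3ccccc3)cc2O[C@@H]1c1ccc(OCc2ccccc2)cc1)c1c(OCc2ccc(OC)cc2)cc(OCc2ccccc2)cc1OCc1ccccc1
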